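**Retrosynthetic overview** (positions follow the azulene numbering of the target: C1 ketone, C3 isopropyl, C3a OH, C6 methyl, C8 ester oxygen, C8a methyl)

1. Last operations: acylation of the C8 hydroxyl with 4-methoxybenzoyl chloride, the C8 oxygen having been carried as a 4-methoxybenzyl (PMB) ether.
2. Key bond C2–C3, five-membered ring formed last: 5-exo cyclisation of an α-keto radical (an enolonium-type, acceptor α-carbon released from a chloromethyl ketone) onto an isobutenyl group. This sets C3 and turns the alkene into the isopropyl group.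
3. C3a–C3: isobutenyl Grignard addition to the ketone of a cycloheptenone β-keto ester; the ester is then homologated to the chloromethyl ketone (C1, C2).
4. Seven-membered ring formed first: ring-closing metathesis making C6=C7.
5. C8a–C8: Pd-catalysed asymmetric addition of an α-methyl β-keto ester to PMB-oxyallene (sets C8 and C8a); the keto ester comes from dianion alkylation of methyl 2-methylacetoacetate.

The sense of induction of the Trost ligand in step 4 is not assigned in advance; whichever antipode gives the drawn configuration is used.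

**Route**

Step 1
Reactants: 1 prop-2-yn-1-ol; 2 4-methoxybenzyl chloride
Product: 3 1-methoxy-4-[(prop-2-yn-1-yloxy)methyl]benzene
Conditions: NaH, n-Bu4NI (cat.), THF, 0 °C → rt
Reagents that add atoms: none
Why: Williamson ether synthesis of a primary alkoxide with a benzylic chloride; no stereocentre.

Step 2
Reactants: 3 1-methoxy-4-[(prop-2-yn-1-yloxy)methyl]benzene
Product: 4 1-methoxy-4-[(propa-1,2-dien-1-yloxy)methyl]benzene
Conditions: KOt-Bu (0.3 equiv), THF, 0 °C → rt
Reagents that add atoms: none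
Why: Base-catalysed propargyl-to-allenyl ether isomerisation, the standard preparation of alkoxyallenes; no stereocentre.

Step 3
Reactants: 5 methyl 2-methyl-3-oxobutanoate; 6 3-chloro-2-methylprop-1-ene
Product: 7 methyl 2,6-dimethyl-3-oxohept-6-enoate (racemic, C2 enolisable)
Conditions: NaH, THF, 0 °C; n-BuLi, 0 °C; 6, 0 °C → rt; 1 M HCl
Reagents that add atoms: none
Why: Huckin–Weiler dianion alkylation, in which only the more reactive terminal (γ) carbanion is alkylated by the allylic chloride; the C2 centre stays labile and is fixed in step 4.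

Step 4
Reactants: 7 methyl 2,6-dimethyl-3-oxohept-6-enoate; 4 1-methoxy-4-[(propa-1,2-dien-1-yloxy)methyl]benzene
Product: 8 methyl (2S)-2-[(1R)-1-[(4-methoxyphenyl)methoxy]prop-2-en-1-yl]-2,6-dimethyl-3-oxohept-6-enoate
Conditions: Pd2(dba)3·CHCl3 (2.5 mol %), DACH-phenyl Trost ligand (7.5 mol %, enantiomer giving the configuration of 8), PhCO2H (10 mol %), Et3N (10 mol %), CH2Cl2, 25 °C
Reagents that add atoms: none
Why: Trost asymmetric hydroalkylation of an alkoxyallene, in which Pd–H adds to the allene and the β-keto ester enolate attacks the oxygen-bearing terminus of the 1-alkoxy-π-allyl complex; the ligand pocket sets the ether carbon (future C8) as R and selects the enolate face so that the quaternary carbon (future C8a) is S.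

Step 5
Reactants: 8 methyl (2S)-2-[(1R)-1-[(4-methoxyphenyl)methoxy]prop-2-en-1-yl]-2,6-dimethyl-3-oxohept-6-enoate
Product: 9 methyl (1S,7R)-7-[(4-methoxyphenyl)methoxy]-1,5-dimethyl-2-oxocyclohept-5-ene-1-carboxylate
Conditions: second-generation Grubbs catalyst (5 mol %), CH2Cl2 (5 mM), 40 °C
Reagents that add atoms: none
Why: Ring-closing metathesis of the vinyl group with the 1,1-disubstituted alkene, helped by the quaternary centre, gives the trisubstituted cycloheptene (C6=C7); no stereocentre is formed or touched.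

Step 6
Reactants: 9 methyl (1S,7R)-7-[(4-methoxyphenyl)methoxy]-1,5-dimethyl-2-oxocyclohept-5-ene-1-carboxylate; 10 (2-methylprop-1-en-1-yl)magnesium bromide
Product: 11 methyl (1S,2S,7R)-2-hydroxy-7-[(4-methoxyphenyl)methoxy]-1,5-dimethyl-2-(2-methylprop-1-en-1-yl)cyclohept-5-ene-1-carboxylate
Conditions: 10 (1.5 equiv), LaCl3·2LiCl (1.0 equiv), THF, 0 °C; H2O
Reagents that add atoms: none
Why: Lanthanum-promoted (Knochel-type) Grignard 1,2-addition in which the ketone and ester carbonyls chelate the Lewis acid and the alkenyl group enters from the methyl-bearing face opposite the ester, so the tertiary carbinol (future C3a) is S with OH cis to the ester and the alkenyl group trans to it, as the trans ring fusion needs.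

Step 7
Reactants: 11 methyl (1S,2S,7R)-2-hydroxy-7-[(4-methoxyphenyl)methoxy]-1,5-dimethyl-2-(2-methylprop-1-en-1-yl)cyclohept-5-ene-1-carboxylate
Product: 12 2-chloro-1-[(1S,2S,7R)-2-hydroxy-7-[(4-methoxyphenyl)methoxy]-1,5-dimethyl-2-(2-methylprop-1-en-1-yl)cyclohept-5-en-1-yl]ethan-1-one
Conditions: MeLi (1.0 equiv), THF, −78 °C; ICH2Cl (3.0 equiv), MeLi·LiBr (2.8 equiv), −78 °C; 2 M HCl in Et2O, −78 °C
Reagents that add atoms: chloroiodomethane ClCI
Why: Halomethyllithium homologation of an ester (Barluenga type), in which LiCH2Cl adds once and the tetrahedral adduct, chelated by the neighbouring lithium alkoxide, survives at −78 °C until the acid quench; no stereocentre is affected.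

Step 8
Reactants: 12 2-chloro-1-[(1S,2S,7R)-2-hydroxy-7-[(4-methoxyphenyl)methoxy]-1,5-dimethyl-2-(2-methylprop-1-en-1-yl)cyclohept-5-en-1-yl]ethan-1-one
Product: 13 (3R,3aS,8R,8aS)-3a-hydroxy-8-[(4-methoxyphenyl)methoxy]-6,8a-dimethyl-3-(propan-2-yl)-3,3a,4,5,8,8a-hexahydroazulen-1(2H)-one
Conditions: Bu3SnH (1.3 equiv, slow addition), AIBN (0.2 equiv), benzene (5 mM), 80 °C
Reagents that add atoms: none
Why: Tin hydride-mediated 5-exo-trig radical cyclisation (Stork/Curran type) in which the electrophilic α-keto radical at C2 (the enolonium-type carbon) adds to the electron-rich CH terminus of the isobutenyl group (C3), joining two carbons that are both donor positions of the 1,4-oxygenated C1–C3a unit, and the tertiary radical then takes hydrogen from Bu3SnH to become the isopropyl group; C3 is set R because the alkene reacts in the rotamer that puts the small C3a–OH, not the ring CH2, next to the cis methyl (1,3-allylic strain), and the trans-disposed side chains give the trans ring fusion.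

Step 9
Reactants: 13 (3R,3aS,8R,8aS)-3a-hydroxy-8-[(4-methoxyphenyl)methoxy]-6,8a-dimethyl-3-(propan-2-yl)-3,3a,4,5,8,8a-hexahydroazulen-1(2H)-one
Product: 14 (3R,3aS,8R,8aS)-3a,8-dihydroxy-6,8a-dimethyl-3-(propan-2-yl)-3,3a,4,5,8,8a-hexahydroazulen-1(2H)-one
Conditions: DDQ (1.3 equiv), CH2Cl2–pH 7 buffer (10:1), 0 °C
Reagents that add atoms: none
Why: Oxidative PMB ether cleavage (Oikawa–Yonemitsu), where hydride abstraction at the electron-rich benzylic CH2 is much faster than any reaction of the alkene, ketone or tertiary alcohol; no stereocentre is touched.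

Step 10
Reactants: 14 (3R,3aS,8R,8aS)-3a,8-dihydroxy-6,8a-dimethyl-3-(propan-2-yl)-3,3a,4,5,8,8a-hexahydroazulen-1(2H)-one; 15 4-methoxybenzoyl chloride
Product: 16 (3R,3aS,8R,8aS)-3a-hydroxy-6,8a-dimethyl-1-oxo-3-(propan-2-yl)-1,2,3,3a,4,5,8,8a-octahydroazulen-8-yl 4-methoxybenzoate
Conditions: pyridine, DMAP (0.1 equiv), CH2Cl2, 0 °C → rt
Reagents that add atoms: none
Why: DMAP-catalysed acylation, selective for the secondary allylic C8 hydroxyl over the much more hindered tertiary C3a hydroxyl; configuration at C8 is retained.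

**Compound list**

1 | prop-2-yn-1-ol | C#CCO | starting material
2 | 4-methoxybenzyl chloride | COc1ccc(CCl)cc1 | starting material
3 | 1-methoxy-4-[(prop-2-yn-1-yloxy)methyl]benzene | COc1ccc(COCC#C)cc1 | intermediate
4 | 1-methoxy-4-[(propa-1,2-dien-1-yloxy)methyl]benzene | COc1ccc(COC=C=C)cc1 | intermediate
5 | methyl 2-methyl-3-oxobutanoate | COC(=O)C(C)C(C)=O | starting material
6 | 3-chloro-2-methylprop-1-ene | CC(=C)CCl | starting material
7 | methyl 2,6-dimethyl-3-oxohept-6-enoate (racemic) | COC(=O)C(C)C(=O)CCC(C)=C | intermediate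
8 | methyl (2S)-2-[(1R)-1-[(4-methoxyphenyl)methoxy]prop-2-en-1-yl]-2,6-dimethyl-3-oxohept-6-enoate | COC(=O)[C@](C)(C(=O)CCC(C)=C)[C@H](OCc1ccc(OC)cc1)C=C | intermediate
9 | methyl (1S,7R)-7-[(4-methoxyphenyl)methoxy]-1,5-dimethyl-2-oxocyclohept-5-ene-1-carboxylate | COC(=O)[C@]1(C)C(=O)CCC(C)=C[C@H]1OCc2ccc(OC)cc2 | intermediate
10 | (2-methylprop-1-en-1-yl)magnesium bromide | CC(C)=C[Mg]Br | starting material
11 | methyl (1S,2S,7R)-2-hydroxy-7-[(4-methoxyphenyl)methoxy]-1,5-dimethyl-2-(2-methylprop-1-en-1-yl)cyclohept-5-ene-1-carboxylate | COC(=O)[C@]1(C)[C@@](O)(C=C(C)C)CCC(C)=C[C@H]1OCc2ccc(OC)cc2 | intermediate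
12 | 2-chloro-1-[(1S,2S,7R)-2-hydroxy-7-[(4-methoxyphenyl)methoxy]-1,5-dimethyl-2-(2-methylprop-1-en-1-yl)cyclohept-5-en-1-yl]ethan-1-one | ClCC(=O)[C@]1(C)[C@@](O)(C=C(C)C)CCC(C)=C[C@H]1OCc2ccc(OC)cc2 | intermediate
13 | (3R,3aS,8R,8aS)-3a-hydroxy-8-[(4-methoxyphenyl)methoxy]-6,8a-dimethyl-3-(propan-2-yl)-3,3a,4,5,8,8a-hexahydroazulen-1(2H)-one | COc1ccc(CO[C@@H]2C=C(C)CC[C@]3(O)[C@@H](C(C)C)CC(=O)[C@@]23C)cc1 | intermediate
14 | (3R,3aS,8R,8aS)-3a,8-dihydroxy-6,8a-dimethyl-3-(propan-2-yl)-3,3a,4,5,8,8a-hexahydroazulen-1(2H)-one | O[C@@H]1C=C(C)CC[C@]2(O)[C@@H](C(C)C)CC(=O)[C@@]12C | intermediate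
15 | 4-methoxybenzoyl chloride | COc1ccc(C(=O)Cl)cc1 | starting material
16 | (3R,3aS,8R,8aS)-3a-hydroxy-6,8a-dimethyl-1-oxo-3-(propan-2-yl)-1,2,3,3a,4,5,8,8a-octahydroazulen-8-yl 4-methoxybenzoate | COc1ccc(C(=O)O[C@@H]2C=C(C)CC[C@]3(O)[C@@H](C(C)C)CC(=O)[C@@]23C)cc1 | target

**Step count**

Total: 10 steps. Longest linear sequence: 9 steps (1, 2, 4, 5, 6, 7, 8, 9, 10).

**Steps most likely to fail**

Step 8 (key radical cyclisation). The α-keto radical could instead be reduced before it cyclises, or add to the ring alkene to give a bridged product, and the trans-fused closure is the strained mode. Fallback: set out from 9 and close the same ring through the C1–C2 bond with an acyl anion equivalent. (3-Methylbut-1-en-2-yl)lithium (from 2-bromo-3-methylbut-1-ene and t-BuLi) with CeCl3 in THF at −78 °C adds to the ketone to give methyl (1S,2S,7R)-2-hydroxy-7-[(4-methoxyphenyl)methoxy]-1,5-dimethyl-2-(3-methylbut-1-en-2-yl)cyclohept-5-ene-1-carboxylate F7. Reduction with i-Bu2AlH (CH2Cl2, −78 °C) gives (1S,2S,7R)-2-hydroxy-7-[(4-methoxyphenyl)methoxy]-1,5-dimethyl-2-(3-methylbut-1-en-2-yl)cyclohept-5-ene-1-carbaldehyde F8. Intramolecular hydroacylation with [Rh(BINAP)]ClO4 (5 mol %, its enantiomer chosen for 3R; CH2Cl2, 25–40 °C) adds the acyl–Rh–H unit across the 1,1-disubstituted alkene and returns to the route at 13. In this variant the substrate's own preference (isopropyl next to OH in the reacting rotamer) favours the C3 epimer, so the chiral ligand has to override it; that is why it is only the fallback.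

Step 4 (two stereocentres in one step). Enantioselectivity at the ether carbon is well precedented, but the diastereoselectivity at the quaternary carbon of an acyclic α-methyl β-keto ester is uncertain. Fallback: set the pair by auxiliary and chelate control instead of catalyst control.
- Setting out from 6, alkylation of the lithium enolate of N-methoxy-N-methylacetamide (LDA, THF, −78 °C) gives N-methoxy-N,4-dimethylpent-4-enamide F1.
- Evans syn-aldol reaction of (4S)-4-benzyl-3-propanoyl-1,3-oxazolidin-2-one with acrolein (Bu2BOTf, Et3N, CH2Cl2, −78 °C) gives (4S)-4-benzyl-3-[(2S,3R)-3-hydroxy-2-methylpent-4-enoyl]-1,3-oxazolidin-2-one F2, and NaOMe in MeOH releases methyl (2S,3R)-3-hydroxy-2-methylpent-4-enoate F3.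
- Fráter–Seebach C-acylation of the dianion of F3 (LDA, 2.2 equiv, THF, −78 °C) with F1 places the acyl group anti to the alkoxide and gives methyl (2S)-2-[(1R)-1-hydroxyprop-2-en-1-yl]-2,6-dimethyl-3-oxohept-6-enoate F4.
- 4-Methoxybenzyl 2,2,2-trichloroacetimidate with catalytic La(OTf)3 then protects the hydroxyl and the route is rejoined at 8.

Step 7 (carbenoid addition to a neopentylic ester). The ester sits on a quaternary carbon and may react too slowly before LiCH2Cl decomposes. Fallback: a redox detour through the less hindered aldehyde. Setting out from 11, i-Bu2AlH (2.2 equiv, CH2Cl2, −78 °C) gives (1S,2S,7R)-2-hydroxy-7-[(4-methoxyphenyl)methoxy]-1,5-dimethyl-2-(2-methylprop-1-en-1-yl)cyclohept-5-ene-1-carbaldehyde F5. LiCH2Cl (ICH2Cl, MeLi·LiBr, THF, −78 °C) adds to the aldehyde to give 2-chloro-1-[(1S,2S,7R)-2-hydroxy-7-[(4-methoxyphenyl)methoxy]-1,5-dimethyl-2-(2-methylprop-1-en-1-yl)cyclohept-5-en-1-yl]ethan-1-ol F6 as a mixture of carbinol epimers. Dess–Martin periodinane (CH2Cl2, NaHCO3) oxidises the secondary alcohol and the route is rejoined at 12.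

**Further compounds**

F1 | step 4 | N-methoxy-N,4-dimethylpent-4-enamide | CON(C)C(=O)CCC(C)=C
F2 | step 4 | (4S)-4-benzyl-3-[(2S,3R)-3-hydroxy-2-methylpent-4-enoyl]-1,3-oxazolidin-2-one | O=C1OC[C@H](Cc2ccccc2)N1C(=O)[C@@H](C)[C@H](O)C=C
F3 | step 4 | methyl (2S,3R)-3-hydroxy-2-methylpent-4-enoate | COC(=O)[C@@H](C)[C@H](O)C=C
F4 | step 4 | methyl (2S)-2-[(1R)-1-hydroxyprop-2-en-1-yl]-2,6-dimethyl-3-oxohept-6-enoate | COC(=O)[C@](C)(C(=O)CCC(C)=C)[C@H](O)C=C
F5 | step 7 | (1S,2S,7R)-2-hydroxy-7-[(4-methoxyphenyl)methoxy]-1,5-dimethyl-2-(2-methylprop-1-en-1-yl)cyclohept-5-ene-1-carbaldehyde | O=C[C@]1(C)[C@@](O)(C=C(C)C)CCC(C)=C[C@H]1OCc2ccc(OC)cc2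
F6 | step 7 | 2-chloro-1-[(1S,2S,7R)-2-hydroxy-7-[(4-methoxyphenyl)methoxy]-1,5-dimethyl-2-(2-methylprop-1-en-1-yl)cyclohept-5-en-1-yl]ethan-1-ol (carbinol epimers) | ClCC(O)[C@]1(C)[C@@](O)(C=C(C)C)CCC(C)=C[C@H]1OCc2ccc(OC)cc2
F7 | step 8 | methyl (1S,2S,7R)-2-hydroxy-7-[(4-methoxyphenyl)methoxy]-1,5-dimethyl-2-(3-methylbut-1-en-2-yl)cyclohept-5-ene-1-carboxylate | COC(=O)[C@]1(C)[C@@](O)(C(=C)C(C)C)CCC(C)=C[C@H]1OCc2ccc(OC)cc2
F8 | step 8 | (1S,2S,7R)-2-hydroxy-7-[(4-methoxyphenyl)methoxy]-1,5-dimethyl-2-(3-methylbut-1-en-2-yl)cyclohept-5-ene-1-carbaldehyde | O=C[C@]1(C)[C@@](O)(C(=C)C(C)C)CCC(C)=C[C@H]1OCc2ccc(OC)cc2
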